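## Structural features

Larreantin is an achiral 1,4-naphthoquinone. The quinone ring (C1–C4) has carbonyl groups at C1 and C4 and a methoxy group at C2, which makes it a vinylogous ester. The benzo ring (C4a–C8a) carries a 4-hydroxy-3-methoxybenzyl group at C6, a methyl group at C7 and a 4-hydroxy-3-methoxyphenyl group at C8, and C5–H is its only hydrogen. There is no stereocentre; the C8–aryl axis is flanked by the C7 methyl group and the peri C1 carbonyl, but the guaiacyl ring has no ortho substituent, so the axis is not treated as a stereo-element. The fragile groups are the methoxyquinone (reducible, open to nucleophiles and base), the two free guaiacol hydroxyls (easily oxidised, and acidic enough to interfere with organometallic and diazo chemistry) and the doubly benzylic C6–CH2. The real difficulty is regiochemical: three different carbon substituents sit on the adjacent carbons C6, C7 and C8 next to the ring fusion, and the C2 methoxy group must lie next to the C1 carbonyl, the one peri to the C8 aryl group. The key step uses the position of C8 between C8a, which can carry a carboxyl group as anchor for the later quinone ring, and C7, whose hydrogen is then the only C–H ortho to C8. A C8 iodide can therefore pass palladium to C7 through norbornene, take up the methyl group there and then accept the aryl group at C8 itself.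

## Logic of the disconnections

**22 from 20.** The two phenolic O–H bonds are exchanged for O–benzyl bonds. Free guaiacols would not survive the zinc, palladium, diazo and nitroxyl-radical chemistry, so they stay masked to the end, and benzyl resists every earlier reagent. The forward step must remove benzyl without harming the methoxyquinone; hydrogenolysis passes through 21, which air returns to the quinone.

**20 from 19.** The C1=O bond is removed, so the quinone goes back to a naphthol with hydrogen at C1. This postpones the reactive quinone to the penultimate step and leaves an aromatic ring that a benzannulation can deliver. The forward oxidation must occur at C1 (para to the C4 hydroxyl, peri to the C8 aryl group) and not at C3.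

**19 from 12 and 15.** The bonds C8a–C1, C1–C2, C3–C4 and C4–C4a are cut, which removes the whole oxygenated ring. What remains is an acyl group on C8a whose carbonyl carbon ends as C4, a diazo carbon that ends as C1, and a two-carbon alkyne that brings C2 with its methoxy group and C3. The forward step needs aryl migration, the correct polarity in the [2+2] addition (methoxy-bearing carbon to C1) and closure at C4a. The last is secured because C8, the other ortho carbon, is substituted.

**15 from 13.** The triple bond is traced back to a saturated chloroacetal by two eliminations. This replaces a volatile, poorly available ynol ether by a stable catalogue liquid. The forward step needs three equivalents of a strong amide base and cold handling of the product.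

**12 from 10, and 10 from 9.** The bond between the acyl carbon and the diazo carbon is cut, and the acid is returned to its methyl ester. The ester is the group that the key step needs ortho to the iodide. The forward steps must hydrolyse an ester with one ortho substituent and activate the acid without letting it acylate the neighbouring electron-rich C8 ring.

**9 from 7, 8 and a methyl electrophile.** C7–CH3 and C8–aryl are cut together. This turns a 1,2,3,4-tetrasubstituted benzene into a 1,2,4-trisubstituted aryl iodide, a catalogue boronic acid and a one-carbon reagent. The forward step must functionalise the C–H next to the iodide before the iodide position itself couples, and it must do so at a C–H flanked by the C6 benzyl group.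

**7 from 5.** The C8–I bond is exchanged for C8–N. An amino group survives the preceding cross-coupling, where an iodide would not, and is converted afterwards. The forward step is a diazotisation with iodide displacement in a medium mild enough for benzyl ether and ester.

**5 from 3 and 4, 4 from 2, 2 from 1.** The C6–CH2 bond is cut between the benzo ring and the benzylic carbon. Both halves are then simple: a catalogue bromoanthranilate and a benzylic zinc reagent made in two operations from a catalogue alcohol. The forward coupling must tolerate the free NH2 group and the ester.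

## Other disconnections considered

**Alternative 1: anodic cyclisation of a triaryl-substituted butane.**
- Cut: C8–C8a, with the benzo ring taken back to a saturated carbocycle.
- Forward step: the phenol A1 (one free guaiacol, one benzyl-protected guaiacol, one 2,4,5-trimethoxyphenyl ring on a branched C4 chain) would be oxidised at a carbon anode in (CF3)2CHOH with 2,6-lutidine to the para-quinone methide A2. The trimethoxyphenyl ring would then attack the methide carbon through C8a to give the aryltetralin A3 as a diastereomer mixture.
- In favour: the oxygen pattern of the quinone ring arrives as a 1,2,4-trimethoxyarene, so the later oxidative demethylation of the para pair fixes the quinone regiochemistry. On this point it is better than the chosen plan, whose naphthol oxidation must choose C1 over C3. It also needs no transition metal, no diazo compound and no photochemistry, and uses current as oxidant.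
- Against: A2 has two tethered arenes that can each close a six-membered ring. The benzyl-protected guaiacyl ring offers a carbon para to a methoxy group, whereas C8a is ortho to one methoxy group and meta to two, so the wanted closure is electronically the weaker one. A3 has three sp3 centres at C6, C7 and C8 and a CH2 at C5, all of which must be dehydrogenated, and the oxidants for that also threaten the exocyclic C6–CH2 and the free phenol.
- Comparison: on structure it handles the quinone ring more cleanly and the benzo ring less cleanly. On mechanism its selectivity depends on the relative nucleophilicity of two arenes, whereas the chosen key step is directed by the substrate. On step economy, making A1 with two differentiated phenols, followed by cyclisation, aromatisation, oxidative demethylation and debenzylation, would probably exceed the nine linear steps of the chosen plan.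

**Alternative 2: cationic benzannulation of a dichlorocyclopropyl carbinol.**
- Cut: C4a–C5, with C5 coming from a dichlorocarbene carbon.
- Forward step: SnCl4 would ionise the tertiary carbinol A4, which carries the guaiacyl ring, a 2,3,5-trimethoxyphenyl ring and a 2,2-dichlorocyclopropyl group bearing the methyl and benzyl substituents. The cyclopropane would open, the trimethoxyphenyl ring would close through C4a, and loss of HCl would give the chloronaphthalene A5.
- In favour: the positions of the C6 benzyl, C7 methyl and C8 aryl groups are written into A4 and transferred as such. In positional certainty it equals the chosen plan, and it is better in that no C–H bond at a flanked position has to be functionalised. Like alternative 1 it brings the quinone oxygens in at the arene stage.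
- Against: the chlorine at C5 is foreign to the target and costs a reductive step that must spare or be coordinated with the benzyl ethers. The closure creates a peri contact between C5–Cl and the C4 methoxy group. SnCl4 can attack benzyl ethers, and either aryl group of the cation can in principle close, depending on which one lies cis to the side chain. A4 needs a dichlorocarbene addition to a trisubstituted alkene and two different aryl nucleophiles added in sequence.
- Comparison: on structure it is equal for the benzo ring and better for the quinone oxidation pattern. On mechanism it uses strong Lewis acid on a substrate with four ether types, against mild base and palladium in the chosen step. On step economy it would probably run one to three steps longer because of the dechlorination and oxidative demethylation.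

**Alternative 3: photochemical diazoketone–ynol ether benzannulation.**
- Cut: C8a–C1, C1–C2, C3–C4 and C4–C4a.
- Forward step: irradiation of the diazomethyl ketone A6 with the ynol ether 15 would give the methoxynaphthol A7 through 16 and 17.
- In favour: four bonds and the oxygenated ring are formed in one operation, the methoxy position follows from ketene and ynol ether polarity, and the closure site is fixed because C8 is substituted.
- Against: it needs a diazo compound, light and a volatile alkyne, it still requires a late oxidation, and as a strategy it does not say how the crowded benzoyl precursor is obtained.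
- Comparison: this is not a rival but the same ring construction as step 8 of the chosen plan; A6 is identical with 12 and A7 with 19. On ring formation the two are equal. The chosen key step answers the question this cut leaves open, namely the assembly of the tetrasubstituted arene, and once A6 is in hand the step count is the same.

Key step: step 4

Remark: methoxyacetylene (15) is assumed to need preparation (step 7), and the benzyl-protected vanillyl alcohol 1 is taken as a catalogue compound, which saves the phenol benzylation; trimethylsilyldiazomethane replaces diazomethane for safety.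

## Route

Step 1
Reactants: 1 4-benzyloxy-3-methoxybenzyl alcohol
Product: 2 4-benzyloxy-3-methoxybenzyl chloride
Conditions: SOCl2 (1.2 equiv), CH2Cl2, 0 °C → rt; evaporate, use crude
Reagents that add atoms: thionyl chloride, O=S(Cl)Cl
Why: Chlorodehydroxylation of an electron-rich benzylic alcohol through its chlorosulfite should be fast at 0 °C; the aryl benzyl and methyl ethers are inert, and the labile chloride is used without purification.

Step 2
Reactants: 2 4-benzyloxy-3-methoxybenzyl chloride; 3 methyl 2-amino-4-bromobenzoate
Product: 5 methyl 2-amino-4-(4-benzyloxy-3-methoxybenzyl)benzoate, via benzylzinc chloride 4 (not isolated)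
Conditions: Zn dust, LiCl, THF, 25 °C; then 3, Pd(OAc)2 (2 mol %), SPhos (4 mol %), THF, 25 → 50 °C
Reagents that add atoms: none
Why: LiCl-assisted zinc insertion into the benzylic C–Cl bond should give 4, and Negishi cross-coupling with Pd(OAc)2 and the biarylphosphine SPhos is the reaction type that tolerates a free aniline N–H and an ester; the C–Br bond para to the ester adds readily to zerovalent palladium, forming the C6–CH2 bond.

Step 3
Reactants: 5 methyl 2-amino-4-(4-benzyloxy-3-methoxybenzyl)benzoate
Product: 7 methyl 4-(4-benzyloxy-3-methoxybenzyl)-2-iodobenzoate, via arenediazonium tosylate 6 (not isolated)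
Conditions: p-TsOH·H2O (3 equiv), NaNO2 (2 equiv), KI (2.5 equiv), MeCN/H2O, 10 °C → rt
Reagents that add atoms: potassium iodide, [K+].[I-]
Why: Diazotisation of the anthranilate gives a comparatively stable arenediazonium tosylate, and iodide displaces dinitrogen without copper (Sandmeyer-type iododediazoniation); the weakly acidic medium spares the benzyl ether and the ester.

Step 4
Reactants: 7 methyl 4-(4-benzyloxy-3-methoxybenzyl)-2-iodobenzoate; 8 4-benzyloxy-3-methoxyphenylboronic acid
Product: 9 methyl 2-(4-benzyloxy-3-methoxyphenyl)-4-(4-benzyloxy-3-methoxybenzyl)-3-methylbenzoate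
Conditions: Pd(OAc)2 (10 mol %), tri(2-furyl)phosphine (22 mol %), norbornene (2 equiv), MeI (4 equiv), 8 (1.5 equiv), K2CO3 (4 equiv), DMF, 90 °C, sealed tube
Reagents that add atoms: iodomethane, CI
Why: Zerovalent palladium, formed from Pd(OAc)2 and the phosphine, inserts into the C8–I bond of 7, and the arylpalladium iodide adds to the exo face of norbornene to give a norbornylpalladium species with no accessible syn β-hydrogen. Carbonate-assisted palladation of C7–H then closes a five-membered aryl–norbornyl palladacycle of divalent palladium. Oxidative addition of iodomethane gives a tetravalent palladium intermediate, and reductive elimination forms the C7–CH3 bond. With C8 now flanked by the C8a ester carbon and the C7 methyl group, steric compression drives β-carbon elimination, which expels norbornene and returns an arylpalladium iodide at C8. Transmetalation with boronic acid 8 and reductive elimination form the C8–aryl bond and regenerate zerovalent palladium. The closest known reaction type is the Catellani ortho-alkylation of an ortho-substituted aryl iodide with Suzuki–Miyaura termination; no ring is closed and no stereocentre is formed. Site selectivity comes from the substrate, since the ester blocks C8a and C7–H is the only hydrogen ortho to C8, and the smallest electrophile is used because C7 is flanked by the C6 benzyl group. Sequence selectivity rests on norbornene insertion outrunning transmetalation at the first arylpalladium stage and on the doubly ortho-substituted arylpalladium formed after methylation no longer holding norbornene, so that only then does the boronic acid intercept it.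

Step 5
Reactants: 9 methyl 2-(4-benzyloxy-3-methoxyphenyl)-4-(4-benzyloxy-3-methoxybenzyl)-3-methylbenzoate
Product: 10 2-(4-benzyloxy-3-methoxyphenyl)-4-(4-benzyloxy-3-methoxybenzyl)-3-methylbenzoic acid
Conditions: LiOH·H2O (5 equiv), THF/MeOH/H2O, 60 °C; then aq. HCl to pH 2
Reagents that add atoms: lithium hydroxide, [Li+].[OH-]
Why: Saponification by acyl–oxygen cleavage of a methyl benzoate with one ortho substituent needs mild heating but no special reagent; benzyl ethers, the biaryl and the diarylmethane are stable to hydroxide.

Step 6
Reactants: 10 2-(4-benzyloxy-3-methoxyphenyl)-4-(4-benzyloxy-3-methoxybenzyl)-3-methylbenzoic acid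
Product: 12 2-diazo-1-[2-(4-benzyloxy-3-methoxyphenyl)-4-(4-benzyloxy-3-methoxybenzyl)-3-methylphenyl]ethanone, via acid chloride 11 (not isolated)
Conditions: (COCl)2 (1.5 equiv), DMF (cat.), CH2Cl2, 0 °C → rt; evaporate; then TMSCHN2 (2.2 equiv), THF/MeCN, 0 °C → rt
Reagents that add atoms: trimethylsilyldiazomethane, C[Si](C)(C)C=[N+]=[N-]
Why: Acid chloride formation under Vilsmeier catalysis followed by C-acylation of trimethylsilyldiazomethane with loss of chlorotrimethylsilane (diazoketone synthesis of the Arndt–Eistert type) should give the diazomethyl ketone; the non-explosive silyl reagent replaces diazomethane, and low temperature with immediate use of 11 limits acid-promoted side reactions.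

Step 7
Reactants: 13 chloroacetaldehyde dimethyl acetal
Product: 15 methoxyacetylene, via sodium methoxyethynide 14 (not isolated)
Conditions: NaNH2 (3 equiv), liq. NH3, −33 °C; evaporate NH3; then cold aq. NaCl, −20 °C; distil into cold ClCH2CH2Cl
Reagents that add atoms: none
Why: Twofold base-induced elimination (loss of chloride, then of methoxide) with NaNH2 gives the acetylide 14, which is protonated on cold aqueous quench; the ynol ether boils near room temperature and is therefore distilled directly into the solvent of step 8 and kept cold.

Step 8
Reactants: 12 2-diazo-1-[2-(4-benzyloxy-3-methoxyphenyl)-4-(4-benzyloxy-3-methoxybenzyl)-3-methylphenyl]ethanone; 15 methoxyacetylene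
Product: 19 5-(4-benzyloxy-3-methoxyphenyl)-7-(4-benzyloxy-3-methoxybenzyl)-3-methoxy-6-methylnaphthalen-1-ol, via arylketene 16 (not isolated), via cyclobutenone 17 (not isolated), via dienylketene 18 (not isolated)
Conditions: 15 (4 equiv), ClCH2CH2Cl, hν (medium-pressure Hg lamp, borosilicate filter), 5–10 °C, cold-finger condenser; then 80 °C
Reagents that add atoms: none
Why: Photochemical Wolff rearrangement of 12 gives arylketene 16 (aryl shift, forming C8a–C1), and regioselective [2+2] cycloaddition with the ynol ether (alkyne CH to the ketene carbonyl carbon) gives 17. Four-electron electrocyclic opening to 18 and six-electron electrocyclisation onto C4a, the only free ortho carbon, followed by enolisation give the 3-methoxy-1-naphthol (Danheiser-type benzannulation). The stereocentre of racemic 17 is transient and is lost on ring opening.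

Step 9
Reactants: 19 5-(4-benzyloxy-3-methoxyphenyl)-7-(4-benzyloxy-3-methoxybenzyl)-3-methoxy-6-methylnaphthalen-1-ol
Product: 20 8-(4-benzyloxy-3-methoxyphenyl)-6-(4-benzyloxy-3-methoxybenzyl)-2-methoxy-7-methylnaphthalene-1,4-dione
Conditions: (KSO3)2NO (2.5 equiv), KH2PO4, acetone/H2O, 0 °C → rt
Reagents that add atoms: potassium nitrosodisulfonate, [K+].[K+].[O]N(S(=O)(=O)[O-])S(=O)(=O)[O-]
Why: Teuber oxidation: one nitrosodisulfonate radical abstracts the naphthol hydrogen and a second adds at C1, para to the oxygen as is usual for phenols with a free para position, and loss of imidodisulfonate gives the para-quinone; benzyl aryl ethers are inert to this one-electron oxidant.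

Step 10
Reactants: 20 8-(4-benzyloxy-3-methoxyphenyl)-6-(4-benzyloxy-3-methoxybenzyl)-2-methoxy-7-methylnaphthalene-1,4-dione
Product: 22 larreantin, via naphthohydroquinone 21 (not isolated)
Conditions: H2 (1 atm), 10% Pd/C, EtOAc/MeOH, rt; filter; then air, rt
Reagents that add atoms: none
Why: Hydrogenolysis of the two aryl benzyl ethers over palladium also reduces the quinone to hydroquinone 21, which should autoxidise back to the quinone in air, so that no oxidant able to attack the free guaiacols is needed; diarylmethane C–C bonds and aryl methyl ethers are not hydrogenolysed under these conditions.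

## Compound list

1 | 4-benzyloxy-3-methoxybenzyl alcohol | COc1cc(CO)ccc1OCc1ccccc1 | starting material
2 | 4-benzyloxy-3-methoxybenzyl chloride | COc1cc(CCl)ccc1OCc1ccccc1 | intermediate
3 | methyl 2-amino-4-bromobenzoate | COC(=O)c1ccc(Br)cc1N | starting material
4 | (4-benzyloxy-3-methoxybenzyl)zinc chloride | COc1cc(C[Zn]Cl)ccc1OCc1ccccc1 | intermediate
5 | methyl 2-amino-4-(4-benzyloxy-3-methoxybenzyl)benzoate | COC(=O)c1ccc(Cc2ccc(OCc3ccccc3)c(OC)c2)cc1N | intermediate
6 | 5-(4-benzyloxy-3-methoxybenzyl)-2-(methoxycarbonyl)benzenediazonium 4-methylbenzenesulfonate | COC(=O)c1ccc(Cc2ccc(OCc3ccccc3)c(OC)c2)cc1[N+]#N.Cc1ccc(cc1)S(=O)(=O)[O-] | intermediate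
7 | methyl 4-(4-benzyloxy-3-methoxybenzyl)-2-iodobenzoate | COC(=O)c1ccc(Cc2ccc(OCc3ccccc3)c(OC)c2)cc1I | intermediate
8 | 4-benzyloxy-3-methoxyphenylboronic acid | COc1cc(B(O)O)ccc1OCc1ccccc1 | starting material
9 | methyl 2-(4-benzyloxy-3-methoxyphenyl)-4-(4-benzyloxy-3-methoxybenzyl)-3-methylbenzoate | COC(=O)c1ccc(Cc2ccc(OCc3ccccc3)c(OC)c2)c(C)c1-c1ccc(OCc2ccccc2)c(OC)c1 | intermediate
10 | 2-(4-benzyloxy-3-methoxyphenyl)-4-(4-benzyloxy-3-methoxybenzyl)-3-methylbenzoic acid | OC(=O)c1ccc(Cc2ccc(OCc3ccccc3)c(OC)c2)c(C)c1-c1ccc(OCc2ccccc2)c(OC)c1 | intermediate
11 | 2-(4-benzyloxy-3-methoxyphenyl)-4-(4-benzyloxy-3-methoxybenzyl)-3-methylbenzoyl chloride | ClC(=O)c1ccc(Cc2ccc(OCc3ccccc3)c(OC)c2)c(C)c1-c1ccc(OCc2ccccc2)c(OC)c1 | intermediate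
12 | 2-diazo-1-[2-(4-benzyloxy-3-methoxyphenyl)-4-(4-benzyloxy-3-methoxybenzyl)-3-methylphenyl]ethanone | [N-]=[N+]=CC(=O)c1ccc(Cc2ccc(OCc3ccccc3)c(OC)c2)c(C)c1-c1ccc(OCc2ccccc2)c(OC)c1 | intermediate
13 | chloroacetaldehyde dimethyl acetal (2-chloro-1,1-dimethoxyethane) | COC(CCl)OC | starting material
14 | sodium methoxyethynide | [Na+].[C-]#COC | intermediate
15 | methoxyacetylene (methoxyethyne) | C#COC | intermediate
16 | 2-[2-(4-benzyloxy-3-methoxyphenyl)-4-(4-benzyloxy-3-methoxybenzyl)-3-methylphenyl]ethenone (arylketene) | O=C=Cc1ccc(Cc2ccc(OCc3ccccc3)c(OC)c2)c(C)c1-c1ccc(OCc2ccccc2)c(OC)c1 | intermediate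
17 | 4-[2-(4-benzyloxy-3-methoxyphenyl)-4-(4-benzyloxy-3-methoxybenzyl)-3-methylphenyl]-3-methoxycyclobut-2-en-1-one, racemic | COC1=CC(=O)C1c1ccc(Cc2ccc(OCc3ccccc3)c(OC)c2)c(C)c1-c1ccc(OCc2ccccc2)c(OC)c1 | intermediate
18 | 4-[2-(4-benzyloxy-3-methoxyphenyl)-4-(4-benzyloxy-3-methoxybenzyl)-3-methylphenyl]-3-methoxybuta-1,3-dien-1-one, ketene carbon and aryl group cis about the C3=C4 bond | COC(/C=C=O)=C/c1ccc(Cc2ccc(OCc3ccccc3)c(OC)c2)c(C)c1-c1ccc(OCc2ccccc2)c(OC)c1 | intermediate
19 | 5-(4-benzyloxy-3-methoxyphenyl)-7-(4-benzyloxy-3-methoxybenzyl)-3-methoxy-6-methylnaphthalen-1-ol | COc1cc(O)c2cc(Cc3ccc(OCc4ccccc4)c(OC)c3)c(C)c(-c3ccc(OCc4ccccc4)c(OC)c3)c2c1 | intermediate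
20 | 8-(4-benzyloxy-3-methoxyphenyl)-6-(4-benzyloxy-3-methoxybenzyl)-2-methoxy-7-methylnaphthalene-1,4-dione | COC1=CC(=O)c2cc(Cc3ccc(OCc4ccccc4)c(OC)c3)c(C)c(-c3ccc(OCc4ccccc4)c(OC)c3)c2C1=O | intermediate
21 | 8-(4-hydroxy-3-methoxyphenyl)-6-(4-hydroxy-3-methoxybenzyl)-2-methoxy-7-methylnaphthalene-1,4-diol | COc1cc(O)c2cc(Cc3ccc(O)c(OC)c3)c(C)c(-c3ccc(O)c(OC)c3)c2c1O | intermediate
22 | larreantin, 8-(4-hydroxy-3-methoxyphenyl)-6-(4-hydroxy-3-methoxybenzyl)-2-methoxy-7-methylnaphthalene-1,4-dione | COC1=CC(=O)c2cc(Cc3ccc(O)c(OC)c3)c(C)c(-c3ccc(O)c(OC)c3)c2C1=O | target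

## Step count and least certain steps

Total: 10 steps. Longest linear sequence: 9 steps (steps 1–6, 8, 9 and 10, from 1); step 7 is a one-step side branch.

**Step 4 (key step).** Palladation of C7–H, which is flanked by the C6 benzyl group, may be slow. The first arylpalladium species could then couple directly with 8 without methylation, or the palladacycle could collapse with retention of norbornene; iodomethane may also be lost from the hot basic mixture. The fallback buys the methyl group in place. It sets out from 2 (as its zinc reagent 4) and returns at 9. The catalogue acid 2-amino-4-bromo-3-methylbenzoic acid F1 would be esterified (SOCl2, MeOH) to methyl 2-amino-4-bromo-3-methylbenzoate F2. Negishi coupling with 4 (Pd(OAc)2, SPhos, THF) would give methyl 2-amino-4-(4-benzyloxy-3-methoxybenzyl)-3-methylbenzoate F3. Diazotisation with iodide displacement as in step 3 would give methyl 4-(4-benzyloxy-3-methoxybenzyl)-2-iodo-3-methylbenzoate F4, and Suzuki–Miyaura coupling of F4 with 8 (Pd(OAc)2, SPhos, K3PO4, toluene/H2O, 90 °C) would give 9.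

**Step 8.** The ketocarbene or the arylketene may be captured by the neighbouring electron-rich C8 aryl ring instead of the ynol ether. Other hazards are evaporation of the volatile alkyne from the irradiated solution, O-acylation of the product naphthol by ketene, and photodegradation of the naphthol. The fallback separates ketene formation from light. It sets out from 12 and returns at 19. Silver-promoted Wolff rearrangement in water (PhCO2Ag, Et3N, THF/H2O) would give [2-(4-benzyloxy-3-methoxyphenyl)-4-(4-benzyloxy-3-methoxybenzyl)-3-methylphenyl]acetic acid F5. (COCl)2 would give the arylacetyl chloride F6, and slow addition of Et3N to F6 and 15 in CH2Cl2 at 0 °C would generate 16 by dehydrochlorination. Thermal [2+2] addition would then give 17, and heating at 80 °C would give 19.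

**Step 6.** Under the HCl released, the acid chloride 11 may acylate the adjacent C8 aryl ring (ring closure to a fluorenone), and HCl may convert the diazoketone into a chloromethyl ketone. The fallback avoids the acid chloride. It sets out from 10 and returns at 12. MeLi (2.2 equiv, THF, 0 °C) would give the methyl ketone 1-[2-(4-benzyloxy-3-methoxyphenyl)-4-(4-benzyloxy-3-methoxybenzyl)-3-methylphenyl]ethanone F7. Trifluoroacetylation (LiN(SiMe3)2, CF3CO2CH2CF3, THF, −78 °C) would give the trifluoromethyl 1,3-diketone F8, and detrifluoroacetylative diazo transfer (MsN3, Et3N, H2O, MeCN) would give 12.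

**Step 9.** The second nitrosodisulfonate radical may add at C3 instead of C1, because C1 is screened by the peri C8 aryl group; this would lead to ortho-quinone formation, and radical dimerisation is also possible. The fallback uses a two-electron oxidation with a small nucleophile. It sets out from 19 and returns at 20. PhI(OAc)2 (2.2 equiv) in MeOH at 0 °C would give the para-quinone monoketal 5-(4-benzyloxy-3-methoxyphenyl)-7-(4-benzyloxy-3-methoxybenzyl)-3,4,4-trimethoxy-6-methylnaphthalen-1(4H)-one F9, and mild acid hydrolysis (aqueous oxalic acid, acetone) would give 20.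

**Step 2.** Zinc insertion into the electron-rich benzylic chloride may be accompanied by Wurtz-type homocoupling, and the zinc reagent may be partly protonated by the NH2 group. The fallback reverses the polarity. It sets out from 3 and returns at 5. Miyaura borylation of 3 (B2pin2, PdCl2(dppf), KOAc, dioxane, 90 °C) would give methyl 2-amino-4-(4,4,5,5-tetramethyl-1,3,2-dioxaborolan-2-yl)benzoate F10, and Suzuki–Miyaura coupling of F10 with 2 (Pd(PPh3)4, K2CO3, DME/H2O, 80 °C) would give 5.

## Further compounds

F1 | step 4 | 2-amino-4-bromo-3-methylbenzoic acid | OC(=O)c1ccc(Br)c(C)c1N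
F2 | step 4 | methyl 2-amino-4-bromo-3-methylbenzoate | COC(=O)c1ccc(Br)c(C)c1N
F3 | step 4 | methyl 2-amino-4-(4-benzyloxy-3-methoxybenzyl)-3-methylbenzoate | COC(=O)c1ccc(Cc2ccc(OCc3ccccc3)c(OC)c2)c(C)c1N
F4 | step 4 | methyl 4-(4-benzyloxy-3-methoxybenzyl)-2-iodo-3-methylbenzoate | COC(=O)c1ccc(Cc2ccc(OCc3ccccc3)c(OC)c2)c(C)c1I
F5 | step 8 | [2-(4-benzyloxy-3-methoxyphenyl)-4-(4-benzyloxy-3-methoxybenzyl)-3-methylphenyl]acetic acid | OC(=O)Cc1ccc(Cc2ccc(OCc3ccccc3)c(OC)c2)c(C)c1-c1ccc(OCc2ccccc2)c(OC)c1
F6 | step 8 | [2-(4-benzyloxy-3-methoxyphenyl)-4-(4-benzyloxy-3-methoxybenzyl)-3-methylphenyl]acetyl chloride | ClC(=O)Cc1ccc(Cc2ccc(OCc3ccccc3)c(OC)c2)c(C)c1-c1ccc(OCc2ccccc2)c(OC)c1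
F7 | step 6 | 1-[2-(4-benzyloxy-3-methoxyphenyl)-4-(4-benzyloxy-3-methoxybenzyl)-3-methylphenyl]ethanone | CC(=O)c1ccc(Cc2ccc(OCc3ccccc3)c(OC)c2)c(C)c1-c1ccc(OCc2ccccc2)c(OC)c1
F8 | step 6 | 4,4,4-trifluoro-1-[2-(4-benzyloxy-3-methoxyphenyl)-4-(4-benzyloxy-3-methoxybenzyl)-3-methylphenyl]butane-1,3-dione | O=C(CC(=O)C(F)(F)F)c1ccc(Cc2ccc(OCc3ccccc3)c(OC)c2)c(C)c1-c1ccc(OCc2ccccc2)c(OC)c1
F9 | step 9 | 5-(4-benzyloxy-3-methoxyphenyl)-7-(4-benzyloxy-3-methoxybenzyl)-3,4,4-trimethoxy-6-methylnaphthalen-1(4H)-one | COC1=CC(=O)c2cc(Cc3ccc(OCc4ccccc4)c(OC)c3)c(C)c(-c3ccc(OCc4ccccc4)c(OC)c3)c2C1(OC)OC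
F10 | step 2 | methyl 2-amino-4-(4,4,5,5-tetramethyl-1,3,2-dioxaborolan-2-yl)benzoate | COC(=O)c1ccc(B2OC(C)(C)C(C)(C)O2)cc1N
A1 | alternative 1 | 4-[3-(4-benzyloxy-3-methoxybenzyl)-2-methyl-4-(2,4,5-trimethoxyphenyl)butyl]-2-methoxyphenol, diastereomer mixture | COc1cc(OC)c(CC(Cc2ccc(OCc3ccccc3)c(OC)c2)C(C)Cc2ccc(O)c(OC)c2)cc1OC
A2 | alternative 1 | para-quinone methide of A1, 4-[3-(4-benzyloxy-3-methoxybenzyl)-2-methyl-4-(2,4,5-trimethoxyphenyl)butylidene]-2-methoxycyclohexa-2,5-dien-1-one | COC1=CC(=CC(C)C(Cc2ccc(OCc3ccccc3)c(OC)c2)Cc2cc(OC)c(OC)cc2OC)C=CC1=O
A3 | alternative 1 | 1-(4-hydroxy-3-methoxyphenyl)-3-(4-benzyloxy-3-methoxybenzyl)-5,7,8-trimethoxy-2-methyltetralin, diastereomer mixture | COc1cc(OC)c2c(c1OC)C(c1ccc(O)c(OC)c1)C(C)C(Cc1ccc(OCc3ccccc3)c(OC)c1)C2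
A4 | alternative 2 | (4-benzyloxy-3-methoxyphenyl)[3-(4-benzyloxy-3-methoxybenzyl)-2,2-dichloro-1-methylcyclopropyl](2,3,5-trimethoxyphenyl)methanol, diastereomer mixture | COc1cc(OC)c(OC)c(C(O)(c2ccc(OCc3ccccc3)c(OC)c2)C2(C)C(Cc3ccc(OCc4ccccc4)c(OC)c3)C2(Cl)Cl)c1
A5 | alternative 2 | 8-(4-benzyloxy-3-methoxyphenyl)-6-(4-benzyloxy-3-methoxybenzyl)-5-chloro-1,2,4-trimethoxy-7-methylnaphthalene | COc1cc(OC)c2c(Cl)c(Cc3ccc(OCc4ccccc4)c(OC)c3)c(C)c(-c3ccc(OCc4ccccc4)c(OC)c3)c2c1OC
A6 | alternative 3 | 2-diazo-1-[2-(4-benzyloxy-3-methoxyphenyl)-4-(4-benzyloxy-3-methoxybenzyl)-3-methylphenyl]ethanone (identical with 12) | [N-]=[N+]=CC(=O)c1ccc(Cc2ccc(OCc3ccccc3)c(OC)c2)c(C)c1-c1ccc(OCc2ccccc2)c(OC)c1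
A7 | alternative 3 | 5-(4-benzyloxy-3-methoxyphenyl)-7-(4-benzyloxy-3-methoxybenzyl)-3-methoxy-6-methylnaphthalen-1-ol (identical with 19) | COc1cc(O)c2cc(Cc3ccc(OCc4ccccc4)c(OC)c3)c(C)c(-c3ccc(OCc4ccccc4)c(OC)c3)c2c1
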